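**Strategy.** Ring numbering: C1 (OMe), C2 (=CH), C3 (=C, bearing C7H2OBz), C4 (OH), C5 (OBz), C6 (OH). The plan cuts the C6–C1 bond of the cyclohexene. C1 holds the methyl ether, sits next to the C2=C3 alkene, and has the unprotected carbinol C6 as its other ring neighbour. That is what a γ-methoxyallyl metal leaves behind after attacking an aldehyde. One reductive operation turns an enal dimethyl acetal into this nucleophile, closes the six-membered ring, places the alkene at C2=C3, creates C1 and C6, and leaves O1 methylated and O6 free. The precursor is an acyclic D-erythro hex-4-enal: C6 aldehyde, O5 benzoate, O4 and O7 silyl ethers, C1 dimethyl acetal.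

Key step: step 8

Assumption: (S)-SEGPHOS is taken to give the C4/C5 configuration drawn for 10; this is to be checked by Mosher ester analysis of O4–H, and if the sense is opposite, (R)-SEGPHOS is used with no other change.

Remarks on the design (ring numbering is used for the acyclic compounds too):
- **Stereochemistry.** In the target, O4 and O5 lie on one ring face and O6 and O1 on the other, all four centres being R. C4/C5 of precursor 13 are (R,R), which is erythro and becomes cis in the ring.
- **Protecting groups.** O4 and O7 are both β to C3, a position that carries chromium in the allyl metal. An acyloxy group there would be expelled reductively, so both carry silyl ethers. The only ester sits on the remote O5, and O7 is benzoylated last.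
- **Alkene geometry.** The isomer with C4 cis to C1 is carried. Any leakage of this geometry in step 5 is harmless, because step 8 erases it.
- **Acid sensitivity.** In 4, 5 and 10 a free hydroxyl lies cis to the allylic acetal, so acid could close a 2-methoxy-2,5-dihydrofuran and then form a furan. For this reason the route uses basic work-ups, Et3N-washed silica and a phosphate-buffered allylation.

Step 1
Reactants: 1 dimethyl malonate; 2 2,2-dimethoxyacetaldehyde (commercial aqueous solution)
Product: 3 dimethyl 2-(2,2-dimethoxyethylidene)malonate
Conditions: piperidine (10 mol %), AcOH (10 mol %), toluene, Dean–Stark, reflux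
Reagents that add atoms: none
Why: Knoevenagel condensation: the non-enolisable, strongly electrophilic aldehyde 2 condenses with the malonate under piperidinium acetate catalysis, azeotropic removal of water drives the dehydration, the weakly buffered medium leaves the acetal intact, and two identical ester groups mean that no alkene geometry arises.

Step 2
Reactants: 3 dimethyl 2-(2,2-dimethoxyethylidene)malonate
Product: 4 2-(2,2-dimethoxyethylidene)propane-1,3-diol
Conditions: i-Bu2AlH (DIBAL-H, 5 equiv), CH2Cl2, −78 to 0 °C; aq. potassium sodium tartrate
Reagents that add atoms: none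
Why: Hydride reduction of esters to alcohols: at low temperature in a non-coordinating solvent i-Bu2AlH attacks both conjugated ester carbonyls in the 1,2-sense (an established way from alkylidene malonates to 2-alkylidenepropane-1,3-diols), and the non-acidic tartrate work-up protects the allylic acetal.

Step 3
Reactants: 4 2-(2,2-dimethoxyethylidene)propane-1,3-diol
Product: 5 (E)-2-[(tert-butyldimethylsilyloxy)methyl]-4,4-dimethoxybut-2-en-1-ol (free CH2OH cis to the acetal carbon)
Conditions: NaH (1.0 equiv), THF, 0 °C; TBSCl (1.0 equiv), 0 °C to rt; Et3N-washed silica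
Reagents that add atoms: tert-butyldimethylsilyl chloride, CC(C)(C)[Si](C)(C)Cl
Why: Monosilylation of a diol through its sparingly soluble monosodium alkoxide: one hydroxyl is capped, the CH2OH trans to the bulky CH(OMe)2 group is the more accessible and should react first, which leaves the free CH2OH (future C4) cis to C1, and the minor geometric isomer is separated although it would converge in step 8.

Step 4
Reactants: 6 acrolein; 7 benzoic anhydride
Product: 8 prop-2-ene-1,1-diyl dibenzoate
Conditions: conc. H2SO4 (cat.), CH2Cl2, 0 °C to rt
Reagents that add atoms: none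
Why: Acid-catalysed acylal formation (1,1-addition of an anhydride to an aldehyde), which for acrolein takes place at the carbonyl carbon and leaves the vinyl group free for the allyl transfer.

Step 5
Reactants: 5 (E)-2-[(tert-butyldimethylsilyloxy)methyl]-4,4-dimethoxybut-2-en-1-ol; 8 prop-2-ene-1,1-diyl dibenzoate (2 equiv)
Product: 10 (3S,4R,5Z)-5-[(tert-butyldimethylsilyloxy)methyl]-4-hydroxy-7,7-dimethoxyhepta-1,5-dien-3-yl benzoate, via enal 9 (not isolated)
Conditions: [Ir(cod)Cl]2 (2.5 mol %), (S)-SEGPHOS (5 mol %), 4-cyano-3-nitrobenzoic acid (10 mol %), K3PO4 (1 equiv), THF, 90 °C, sealed tube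
Reagents that add atoms: none
Why: Krische-type iridium-catalysed transfer-hydrogenative carbonyl (α-acyloxy)allylation: the cyclometallated iridium C,O-benzoate dehydrogenates 5 to enal 9, ionises 8 to an (E)-(benzoyloxy)allyliridium species and unites the two through a closed chair transition state that sets C4 and C5 anti (erythro), the SEGPHOS ligand chooses the aldehyde face and so the absolute configuration, and K3PO4 takes up the benzoic acid that would otherwise endanger the acetal.

Step 6
Reactants: 10 (3S,4R,5Z)-5-[(tert-butyldimethylsilyloxy)methyl]-4-hydroxy-7,7-dimethoxyhepta-1,5-dien-3-yl benzoate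
Product: 11 (3S,4R,5Z)-5-[(tert-butyldimethylsilyloxy)methyl]-7,7-dimethoxy-4-(triethylsilyloxy)hepta-1,5-dien-3-yl benzoate
Conditions: TESCl (1.3 equiv), imidazole, DMAP (cat.), CH2Cl2, 0 °C
Reagents that add atoms: chlorotriethylsilane, CC[Si](Cl)(CC)CC
Why: Silyl ether formation with a silyl chloride and imidazole: fast capping of O4 stops O5-to-O4 benzoyl migration, and the chloride is preferred to the triflate because silyl triflate–lutidine mixtures ionise acetals.

Step 7
Reactants: 11 (3S,4R,5Z)-5-[(tert-butyldimethylsilyloxy)methyl]-7,7-dimethoxy-4-(triethylsilyloxy)hepta-1,5-dien-3-yl benzoate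
Product: 13 (2R,3R,4Z)-2-benzoyloxy-4-[(tert-butyldimethylsilyloxy)methyl]-6,6-dimethoxy-3-(triethylsilyloxy)hex-4-enal, via diol 12 (not isolated)
Conditions: OsO4 (2 mol %), NaIO4 (4 equiv), 2,6-lutidine (2 equiv), 1,4-dioxane–H2O 3:1, 0 °C to rt; used at once
Reagents that add atoms: osmium tetroxide, O=[Os](=O)(=O)=O; sodium periodate, [Na+].[O-]I(=O)(=O)=O
Why: Lemieux–Johnson oxidative cleavage in its lutidine-buffered form: the unhindered monosubstituted vinyl group is osmylated ahead of C2=C3, which is trisubstituted, screened by two silyloxy-bearing carbons and deactivated by four allylic C–O bonds, periodate cleaves diol 12 as soon as it forms so that the benzoate has no time to migrate, and the buffer protects the acetal, the triethylsilyl ether and the C5 stereocentre.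

Step 8
Reactants: 13 (2R,3R,4Z)-2-benzoyloxy-4-[(tert-butyldimethylsilyloxy)methyl]-6,6-dimethoxy-3-(triethylsilyloxy)hex-4-enal
Product: 17 (1S,2R,5R,6R)-3-[(tert-butyldimethylsilyloxy)methyl]-6-hydroxy-5-methoxy-2-(triethylsilyloxy)cyclohex-3-en-1-yl benzoate, via iodo ether 14 (not isolated), via allylchromium 15 (not isolated), via chromium alkoxide 16 (not isolated)
Conditions: CrCl2 (8 equiv), 2,6-di-tert-butyl-4-methylpyridine (0.5 equiv), THF (0.005 M in 13), −30 °C; Me3SiI (2.5 equiv) added slowly; −30 to 0 °C; aq. NaHCO3/potassium sodium tartrate
Reagents that add atoms: none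
Why: Proposed new method: Me3SiI exchanges one methoxy group of the allylic acetal, by far the most ionisable group present, for iodide (α-iodo ether 14), two equivalents of divalent chromium reduce the C1–I bond in successive one-electron steps to a trivalent allylchromium that is fluxional over C1–C3 (15), and its C1 terminus adds to the C6 aldehyde to give alkoxide 16, which is hydrolysed on work-up. The closest known reaction type is the intermolecular Nozaki–Hiyama-type coupling of enal acetals with aldehydes under CrCl2/Me3SiI, which runs through γ-alkoxyallylchromium reagents and gives anti 1,2-diol monoethers, whereas the ring-forming version with a fully substituted C3 terminus is untested. The ring closes in a 6-exo-trig mode at the carbonyl group with the allyl unit ending inside the ring: bonding through C3 would need a cyclobutane, so the C3-metallated σ-form reacts with allyl inversion (SE2') at C1, the alkene lands at C2=C3, and free rotation about C2–C3 in that σ-form lets either alkene isomer of 13 reach the cis ring alkene. C6 is set by the tether: with chromium bridging C3 and O6 the transition state is a boat-like bicyclo[2.2.2] array in which the cis pair O4/O5 can sit on the side away from the ligand-laden chromium bridge, and this places O6 trans to O5. C1 is set by the enol-ether geometry: the (E)-methoxyvinyl form keeps OMe outside the forming ring and maps onto C1–OMe cis to C6–OH (the ring counterpart of the anti outcome of the intermolecular reaction), whereas the (Z)-form would have to point OMe into the ring. The step needs cyclisation to beat both intermolecular attack and reductive loss of a β-oxygen: high dilution serves the first, and poor leaving groups (silyl ethers) on O4 and O7, with the only acyl group on the remote O5, serve the second.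

Step 9
Reactants: 17 (1S,2R,5R,6R)-3-[(tert-butyldimethylsilyloxy)methyl]-6-hydroxy-5-methoxy-2-(triethylsilyloxy)cyclohex-3-en-1-yl benzoate
Product: 18 (1R,2R,5R,6R)-2,6-dihydroxy-3-(hydroxymethyl)-5-methoxycyclohex-3-en-1-yl benzoate
Conditions: HF·pyridine, pyridine, THF, 0 °C to rt
Reagents that add atoms: none
Why: Fluoride-induced desilylation with buffered HF·pyridine: both silyl ethers (and any trimethylsilyl group picked up by O6 in step 8) are removed in a mildly acidic medium in which no alkoxide forms, so the O5 benzoate should stay in place, unlike under basic fluoride sources.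

Step 10
Reactants: 18 (1R,2R,5R,6R)-2,6-dihydroxy-3-(hydroxymethyl)-5-methoxycyclohex-3-en-1-yl benzoate
Product: 19 (1R,2R,5R,6R)-3-[(benzoyloxy)methyl]-2,6-dihydroxy-5-methoxycyclohex-3-en-1-yl benzoate (CNP0349013.4)
Conditions: BzCl (1.05 equiv), 2,4,6-collidine, CH2Cl2, −78 to −40 °C
Reagents that add atoms: benzoyl chloride, O=C(Cl)c1ccccc1
Why: Chemoselective acylation of a primary alcohol with an acid chloride and collidine at low temperature: the unhindered primary allylic O7–H reacts much faster than the secondary O4–H and O6–H, each flanked by two substituted ring carbons, and no stereocentre is touched.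

**Compound list**
1 | dimethyl malonate | COC(=O)CC(=O)OC | starting material
2 | 2,2-dimethoxyacetaldehyde | COC(OC)C=O | starting material
3 | dimethyl 2-(2,2-dimethoxyethylidene)malonate | COC(=O)C(=CC(OC)OC)C(=O)OC | intermediate
4 | 2-(2,2-dimethoxyethylidene)propane-1,3-diol | OCC(CO)=CC(OC)OC | intermediate
5 | (E)-2-[(tert-butyldimethylsilyloxy)methyl]-4,4-dimethoxybut-2-en-1-ol | OC/C(CO[Si](C)(C)C(C)(C)C)=C\C(OC)OC | intermediate
6 | acrolein | C=CC=O | starting material
7 | benzoic anhydride | O=C(OC(=O)c1ccccc1)c1ccccc1 | starting material
8 | prop-2-ene-1,1-diyl dibenzoate | C=CC(OC(=O)c1ccccc1)OC(=O)c1ccccc1 | intermediate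
9 | (Z)-2-[(tert-butyldimethylsilyloxy)methyl]-4,4-dimethoxybut-2-enal | O=C/C(CO[Si](C)(C)C(C)(C)C)=C\C(OC)OC | intermediate (not isolated)
10 | (3S,4R,5Z)-5-[(tert-butyldimethylsilyloxy)methyl]-4-hydroxy-7,7-dimethoxyhepta-1,5-dien-3-yl benzoate | C=C[C@H](OC(=O)c1ccccc1)[C@H](O)/C(CO[Si](C)(C)C(C)(C)C)=C\C(OC)OC | intermediate
11 | (3S,4R,5Z)-5-[(tert-butyldimethylsilyloxy)methyl]-7,7-dimethoxy-4-(triethylsilyloxy)hepta-1,5-dien-3-yl benzoate | C=C[C@H](OC(=O)c1ccccc1)[C@H](O[Si](CC)(CC)CC)/C(CO[Si](C)(C)C(C)(C)C)=C\C(OC)OC | intermediate
12 | 1,2-diol from osmylation of the vinyl group of 11 (C6 epimers) | OCC(O)[C@H](OC(=O)c1ccccc1)[C@H](O[Si](CC)(CC)CC)/C(CO[Si](C)(C)C(C)(C)C)=C\C(OC)OC | intermediate (not isolated)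
13 | (2R,3R,4Z)-2-benzoyloxy-4-[(tert-butyldimethylsilyloxy)methyl]-6,6-dimethoxy-3-(triethylsilyloxy)hex-4-enal | O=C[C@H](OC(=O)c1ccccc1)[C@H](O[Si](CC)(CC)CC)/C(CO[Si](C)(C)C(C)(C)C)=C\C(OC)OC | intermediate (precursor of the key step)
14 | C1 α-iodo methyl ether of 13 (C1 epimers) | O=C[C@H](OC(=O)c1ccccc1)[C@H](O[Si](CC)(CC)CC)/C(CO[Si](C)(C)C(C)(C)C)=C\C(I)OC | intermediate (not isolated)
15 | γ-methoxyallylchromium dichloride, drawn as the C3-bound σ-form with (E)-enol ether | O=C[C@H](OC(=O)c1ccccc1)[C@H](O[Si](CC)(CC)CC)C([Cr](Cl)Cl)(CO[Si](C)(C)C(C)(C)C)/C=C/OC | intermediate (not isolated)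
16 | O6 chromium dichloride alkoxide of 17 | CO[C@@H]1C=C(CO[Si](C)(C)C(C)(C)C)[C@@H](O[Si](CC)(CC)CC)[C@@H](OC(=O)c2ccccc2)[C@@H]1O[Cr](Cl)Cl | intermediate (not isolated)
17 | (1S,2R,5R,6R)-3-[(tert-butyldimethylsilyloxy)methyl]-6-hydroxy-5-methoxy-2-(triethylsilyloxy)cyclohex-3-en-1-yl benzoate | CO[C@@H]1C=C(CO[Si](C)(C)C(C)(C)C)[C@@H](O[Si](CC)(CC)CC)[C@@H](OC(=O)c2ccccc2)[C@@H]1O | intermediate (product of the key step)
18 | (1R,2R,5R,6R)-2,6-dihydroxy-3-(hydroxymethyl)-5-methoxycyclohex-3-en-1-yl benzoate | CO[C@@H]1C=C(CO)[C@@H](O)[C@@H](OC(=O)c2ccccc2)[C@@H]1O | intermediate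
19 | (1R,2R,5R,6R)-3-[(benzoyloxy)methyl]-2,6-dihydroxy-5-methoxycyclohex-3-en-1-yl benzoate | CO[C@@H]1C=C(COC(=O)c2ccccc2)[C@@H](O)[C@@H](OC(=O)c2ccccc2)[C@@H]1O | target

**Total step count:** 10. **Longest linear sequence:** 9 (steps 1–3 and 5–10; step 4 makes the allyl donor).

**Steps most likely to fail**

1. **Step 8 (new method).**
   - *Possible failure processes:* reductive elimination of a silyloxy group from the allylchromium; capture of the iodo ether or oxocarbenium stage by the cis silyl ether oxygen followed by aromatisation to a furan; intermolecular coupling through the C3 terminus; or closure through an open transition state with poor facial selectivity at C1 and C6.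
   - *Fallback with known chemistry, from 13 back to 17:* the C6–C1 bond is made intermolecularly and the ring is closed at C2=C3 instead. (E)-3-methoxyallylboronic acid pinacol ester F1 is made from acrolein dimethyl acetal and B2pin2 by copper-catalysed allylic boryl substitution (CuCl, Xantphos, KOt-Bu). F1 is added to aldehyde 13 under chiral phosphoric acid catalysis (TRIP, toluene, −30 °C). The closed chair transition state of allylboration translates the (E)-geometry into the anti C1/C6 pair. The intrinsic facial bias of such aldehydes towards (E)-allylboronates is small, so the catalyst antipode is chosen to give the C6 configuration of 17. This leads to the acyclic methoxy diene F2. Ring-closing metathesis of F2 (second-generation Hoveyda–Grubbs catalyst, toluene, 80 °C) joins the new vinyl carbon to C3, expels the old C1–C2 unit and gives 17.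

2. **Step 5.**
   - *Possible failure processes:* migration of the benzoyl group from O5 to O4 in the hot basic medium, or loss of silanolate from the transient enal.
   - *Fallback, from 5 (with 8) back to 10:* the coupling is run as before, but the donor's benzoate is no longer relied on as the O5 label. The crude, scrambled ester mixture is methanolysed (K2CO3, MeOH, rt) to the anti-diol F3, whose stereocentres are untouched by the scrambling. The ester is then re-installed by tin-catalysed monobenzoylation of the 1,2-diol (Me2SnCl2 cat., BzCl, K2CO3, THF). This reaction stops at the monoester. It should acylate O5, which is flanked only by the vinyl group, rather than O4, which is pressed against the fully substituted C3. This returns to 10, and misplaced ester is recycled through F3.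

3. **Step 7.**
   - *Possible failure processes:* competing osmylation of C2=C3, benzoate migration within the diol, or epimerisation at C5 of the aldehyde.
   - *Fallback, from 11 back to 12 and 13:* the choice between the two alkenes is handed from an electrophilic oxidant to a sterically ruled metal catalyst. Diboration under zerovalent platinum catalysis (Pt(dba)2, B2pin2, toluene, 50 °C) is confined to terminal and strained alkenes and gives the 1,2-bis(boronate) F4. Oxidation with NaBO3·4H2O (THF–H2O) yields diol 12, now isolated, and NaIO4 on silica gel cleaves it to 13.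

**Further compounds**
F1 | step 8 | (E)-3-methoxyallylboronic acid pinacol ester | CO/C=C/CB1OC(C)(C)C(C)(C)O1
F2 | step 8 | (3R,4R,5S,6R,7Z)-7-[(tert-butyldimethylsilyloxy)methyl]-4-hydroxy-3,9,9-trimethoxy-6-(triethylsilyloxy)nona-1,7-dien-5-yl benzoate | C=C[C@@H](OC)[C@@H](O)[C@H](OC(=O)c1ccccc1)[C@H](O[Si](CC)(CC)CC)/C(CO[Si](C)(C)C(C)(C)C)=C\C(OC)OC
F3 | step 5 | (3S,4R,5Z)-5-[(tert-butyldimethylsilyloxy)methyl]-7,7-dimethoxyhepta-1,5-diene-3,4-diol | C=C[C@H](O)[C@H](O)/C(CO[Si](C)(C)C(C)(C)C)=C\C(OC)OC
F4 | step 7 | 1,2-bis(pinacolboronate) from diboration of the vinyl group of 11 (C6 epimers) | CC1(C)OB(OC1(C)C)CC(B1OC(C)(C)C(C)(C)O1)[C@H](OC(=O)c1ccccc1)[C@H](O[Si](CC)(CC)CC)/C(CO[Si](C)(C)C(C)(C)C)=C\C(OC)OC
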